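**Retrosynthetic overview**
- The strategy rests on ring A of the flavone: besides the two fusion carbons C4a and C8a shared with pyranone ring C, it consists of the contiguous carbons C5, C6, C7 and C8, and each of these ends as C–OMe.
- Ring A is therefore cut at C4a–C5 and C8–C8a into a 1,2,3,4-tetraoxygenated butadiene (a silyl ketene acetal) and a ring C 4-pyranone that already carries the 4-methoxyphenyl ring B; since all four diene carbons become C–OMe, either orientation of addition leads to tangeretin.
- A 4-methylphenylsulfinyl group on the future C4a activates the C4a=C8a bond and later leaves as sulfenic acid; together with loss of methanol from the ketene acetal carbon this aromatizes ring A to the 5-hydroxyflavone, which is O-methylated last.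
- Ring order: ring B is purchased; ring C is closed from a sulfur-bearing enaminone and 4-methoxybenzoyl chloride, which fixes the sulfur position without a regiochemical question; ring A is formed last. The diene comes from methyl methoxyacetate in three steps.

Key step: step 8

Remark: tangeretin is achiral, so all stereocentres and double-bond geometries of intermediates are transient and are carried as mixtures; conjugate bases (enolates, thiolate, phenoxide) generated in situ from numbered compounds are treated as forms of those compounds and are not numbered.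

**Route**

Step 1
Reactants: 1 methyl methoxyacetate (2 equiv)
Product: 2 methyl 2,4-dimethoxy-3-oxobutanoate (racemic)
Conditions: NaH (1 equiv per 2 equiv of 1), cat. MeOH, THF, 0 °C → reflux; then 1 M HCl, 0 °C
Reagents that add atoms: none
Why: Claisen self-condensation, in which the ester enolate of 1 acylates a second molecule of 1 and the equilibrium is pulled through by deprotonation of the β-keto ester formed; the labile C2 stereocentre disappears in step 2.

Step 2
Reactants: 2 methyl 2,4-dimethoxy-3-oxobutanoate
Product: 4 methyl 2,3,4-trimethoxybut-2-enoate (E/Z mixture), via dimethyl ketal 3 (not isolated)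
Conditions: HC(OMe)3 (1.5 equiv), cat. H2SO4, rt; then 110 °C with removal of MeOH and HCO2Me; vacuum distillation
Reagents that add atoms: trimethyl orthoformate, COC(OC)OC
Why: Acid-catalysed ketalisation by the orthoformate followed by thermal loss of methanol (enol ether formation via the ketal) should O-methylate the β-keto ester without C-alkylation; the conjugated enoate is the thermodynamic isomer, and any double-bond isomer gives the same dienolate in step 3.

Step 3
Reactants: 4 methyl 2,3,4-trimethoxybut-2-enoate
Product: 5 1,2,3,4-tetramethoxy-1-(trimethylsilyloxy)buta-1,3-diene (mixture of geometric isomers)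
Conditions: LiN(iPr)2 (1.1 equiv), THF, −78 °C; Me3SiCl (1.3 equiv), −78 °C → rt; pentane, filtration, bulb-to-bulb distillation, used at once
Reagents that add atoms: chlorotrimethylsilane, C[Si](C)(C)Cl
Why: γ-Deprotonation of the β-alkoxy enoate gives the vinylogous ester enolate, which the hard silyl chloride traps on oxygen (silyl ketene acetal formation, the standard access to 1,1-dioxygenated dienes); the isomer mixture is used as such because all isomers lead to the same arene.

Step 4
Reactants: 6 4-methylbenzenethiol; 7 chloroacetone
Product: 8 1-[(4-methylphenyl)sulfanyl]propan-2-one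
Conditions: K2CO3 (1.2 equiv), acetone, 0 °C → rt
Reagents that add atoms: none
Why: SN2 thioetherification of the activated primary α-chloro ketone by the soft thiolate.

Step 5
Reactants: 8 1-[(4-methylphenyl)sulfanyl]propan-2-one; 9 N,N-dimethylformamide dimethyl acetal (1.2 equiv)
Product: 10 4-(dimethylamino)-3-[(4-methylphenyl)sulfanyl]but-3-en-2-one (geometric isomers)
Conditions: toluene, 90 °C, MeOH distilled off
Reagents that add atoms: none
Why: Enaminone formation by condensation of the formamide acetal at the more acidic methylene flanked by sulfur and carbonyl, which places the future C8a carbon next to the sulfur-bearing carbon; the methyl group reacts much more slowly.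

Step 6
Reactants: 10 4-(dimethylamino)-3-[(4-methylphenyl)sulfanyl]but-3-en-2-one; 11 4-methoxybenzoyl chloride
Product: 13 2-(4-methoxyphenyl)-5-[(4-methylphenyl)sulfanyl]-4H-pyran-4-one, via enaminodiketone 12 (not isolated)
Conditions: LiN(SiMe3)2 (2.2 equiv), THF, −78 °C; 11 (1.0 equiv), −78 → 0 °C; then CF3CO2H (excess), CH2Cl2, rt
Reagents that add atoms: none
Why: Kinetic enolisation of the only enolisable position (the methyl ketone) and C-acylation by the aroyl chloride give the 1,3-diketone, whose acidic proton is taken up by the second equivalent of base; acid then drives addition of the enol oxygen to the enaminone β-carbon with loss of dimethylamine (acylation–cyclocondensation route to 2-substituted 4-pyranones), so sulfur ends at C5 unambiguously.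

Step 7
Reactants: 13 2-(4-methoxyphenyl)-5-[(4-methylphenyl)sulfanyl]-4H-pyran-4-one
Product: 14 2-(4-methoxyphenyl)-5-[(4-methylphenyl)sulfinyl]-4H-pyran-4-one (racemic sulfoxide)
Conditions: mCPBA (1.0 equiv), CH2Cl2, −40 → 0 °C; aq. Na2S2O3/NaHCO3 wash
Reagents that add atoms: 3-chloroperoxybenzoic acid (mCPBA), OOC(=O)c1cccc(Cl)c1
Why: Chemoselective sulfide-to-sulfoxide oxidation with one equivalent of peracid at low temperature; the electron-poor pyranone double bonds and the anisyl ring should be inert, and the racemic sulfur stereocentre is lost in step 8.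

Step 8
Reactants: 5 1,2,3,4-tetramethoxy-1-(trimethylsilyloxy)buta-1,3-diene (2.5 equiv); 14 2-(4-methoxyphenyl)-5-[(4-methylphenyl)sulfinyl]-4H-pyran-4-one
Product: 18 5-hydroxy-6,7,8-trimethoxy-2-(4-methoxyphenyl)chromen-4-one (5-O-demethyltangeretin), via cycloadduct 15 (not isolated), via dihydro intermediate 16 (not isolated), via silyl ether 17 (not isolated)
Conditions: toluene, 0 °C → rt, then 100 °C; then 1 M HCl, THF, rt
Reagents that add atoms: none
Why: Proposed new method: the electron-rich diene 5 should add in a normal-electron-demand, strongly asynchronous [4+2] reaction across the C5=C6 bond of pyranone 14 (the future C4a=C8a), its CH(OMe) terminus bonding first to the β-carbon C8a and the ketene acetal carbon then closing on the sulfinyl-bearing C4a, so that the six-membered ring A is closed suprafacially at both diene termini (in the stepwise limit, a Mukaiyama–Michael addition followed by six-membered ring closure of the α-sulfinyl enolate onto the silyloxycarbenium ion). The closest known reaction types are cycloadditions of silyloxy and ketene acetal dienes to chromones and 4-pyranones carrying an acceptor at C3, and Diels–Alder/sulfoxide-pyrolysis benzannulations of sulfinyl enones and sulfinylquinones; the combination of a tetraoxygenated diene with a sulfinylpyranone is untested. The sp3 centres of adduct 15 (C4a, C5, C8, C8a) are transient, and the one relationship that matters, sulfinyl cis to H-8a, follows from suprafacial addition to an endocyclic double bond and permits thermal syn elimination of 4-methylbenzenesulfenic acid to give 16. Ionisation of the C5 mixed ketal with loss of methoxide, followed by loss of H-8, should then give aryl silyl ether 17, which the acidic work-up cleaves to the chelated phenol 18; with base excluded, nothing should open the C8a–O1 bond. The selectivity required is reaction at C4a=C8a rather than at the aryl-substituted C2=C3 bond, and the sulfinyl group secures it by making that enone unit doubly activated while its β-carbon stays unsubstituted. The orientation of addition is immaterial, because the reverse regioisomer (8-hydroxy) and any 5-O-methyl product from loss of trimethylsilanol instead of methanol both converge on tangeretin in step 9.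

Step 9
Reactants: 18 5-hydroxy-6,7,8-trimethoxy-2-(4-methoxyphenyl)chromen-4-one
Product: 19 tangeretin, 5,6,7,8-tetramethoxy-2-(4-methoxyphenyl)chromen-4-one
Conditions: Me2SO4 (3 equiv), K2CO3 (5 equiv), acetone, reflux
Reagents that add atoms: dimethyl sulfate, COS(=O)(=O)OC
Why: Williamson O-methylation of the hydrogen-bonded 5-hydroxyl group, which needs the forcing but established dimethyl sulfate/K2CO3/refluxing acetone conditions used for 5-hydroxyflavones.

**Compound list**

1 | methyl methoxyacetate | COCC(=O)OC | starting material
2 | methyl 2,4-dimethoxy-3-oxobutanoate (racemic) | COCC(=O)C(OC)C(=O)OC | intermediate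
3 | methyl 2,3,3,4-tetramethoxybutanoate (dimethyl ketal, racemic, not isolated) | COCC(OC)(OC)C(OC)C(=O)OC | intermediate
4 | methyl 2,3,4-trimethoxybut-2-enoate (E/Z mixture) | COCC(OC)=C(OC)C(=O)OC | intermediate
5 | 1,2,3,4-tetramethoxy-1-(trimethylsilyloxy)buta-1,3-diene (mixture of geometric isomers) | COC=C(OC)C(OC)=C(OC)O[Si](C)(C)C | intermediate
6 | 4-methylbenzenethiol | Cc1ccc(S)cc1 | starting material
7 | chloroacetone (1-chloropropan-2-one) | CC(=O)CCl | starting material
8 | 1-[(4-methylphenyl)sulfanyl]propan-2-one | CC(=O)CSc1ccc(C)cc1 | intermediate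
9 | N,N-dimethylformamide dimethyl acetal | COC(OC)N(C)C | starting material
10 | 4-(dimethylamino)-3-[(4-methylphenyl)sulfanyl]but-3-en-2-one (geometric isomers) | CC(=O)C(Sc1ccc(C)cc1)=CN(C)C | intermediate
11 | 4-methoxybenzoyl chloride | COc1ccc(C(=O)Cl)cc1 | starting material
12 | 5-(dimethylamino)-1-(4-methoxyphenyl)-4-[(4-methylphenyl)sulfanyl]pent-4-ene-1,3-dione (keto/enol and geometric isomers, not isolated) | COc1ccc(cc1)C(=O)CC(=O)C(Sc2ccc(C)cc2)=CN(C)C | intermediate
13 | 2-(4-methoxyphenyl)-5-[(4-methylphenyl)sulfanyl]-4H-pyran-4-one | COc1ccc(-c2cc(=O)c(Sc3ccc(C)cc3)co2)cc1 | intermediate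
14 | 2-(4-methoxyphenyl)-5-[(4-methylphenyl)sulfinyl]-4H-pyran-4-one (racemic at sulfur) | COc1ccc(-c2cc(=O)c(S(=O)c3ccc(C)cc3)co2)cc1 | intermediate
15 | 5,6,7,8-tetramethoxy-2-(4-methoxyphenyl)-4a-[(4-methylphenyl)sulfinyl]-5-(trimethylsilyloxy)-4a,5,8,8a-tetrahydro-4H-chromen-4-one (cycloadduct, sulfinyl cis to H-8a, diastereomer mixture at C5, C8 and sulfur, not isolated) | COc1ccc(cc1)C2=CC(=O)C3(S(=O)c4ccc(C)cc4)C(O2)C(OC)C(OC)=C(OC)C3(OC)O[Si](C)(C)C | intermediate
16 | 5,6,7,8-tetramethoxy-2-(4-methoxyphenyl)-5-(trimethylsilyloxy)-5,8-dihydro-4H-chromen-4-one (diastereomer mixture, not isolated) | COc1ccc(cc1)C2=CC(=O)C3=C(O2)C(OC)C(OC)=C(OC)C3(OC)O[Si](C)(C)C | intermediate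
17 | 6,7,8-trimethoxy-2-(4-methoxyphenyl)-5-(trimethylsilyloxy)-4H-chromen-4-one (not isolated) | COc1ccc(-c2cc(=O)c3c(O[Si](C)(C)C)c(OC)c(OC)c(OC)c3o2)cc1 | intermediate
18 | 5-hydroxy-6,7,8-trimethoxy-2-(4-methoxyphenyl)chromen-4-one (5-O-demethyltangeretin) | COc1ccc(-c2cc(=O)c3c(O)c(OC)c(OC)c(OC)c3o2)cc1 | intermediate
19 | tangeretin, 5,6,7,8-tetramethoxy-2-(4-methoxyphenyl)chromen-4-one | COc1ccc(-c2cc(=O)c3c(OC)c(OC)c(OC)c(OC)c3o2)cc1 | target

**Summary**

Total step count: 9 (steps 1–3 for the diene, steps 4–7 for the sulfinylpyranone, steps 8 and 9 after convergence).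
Longest linear sequence: 6 steps (steps 4, 5, 6, 7, 8, 9, from 4-methylbenzenethiol and chloroacetone).

**Steps most likely to fail**

1. Step 8 (proposed new method). The fully substituted diene may act only as a nucleophile and stop after the first C–C bond, with silyl transfer to the pyranone enolate and no ring closure. The ketene acetal may also silylate the sulfoxide oxygen and divert the dienophile into Pummerer-type chemistry, or the adduct may open at C8a–O1 instead of losing sulfenic acid. Fallback (known chemistry; ring A is brought in preformed and ring C is closed last): it sets out from acid chloride 11 and comes back to the route at tangeretin 19. Commercially available 1-(2-hydroxy-3,4,5,6-tetramethoxyphenyl)ethanone F1 is O-acylated with 11 (pyridine, rt) to give 2-acetyl-3,4,5,6-tetramethoxyphenyl 4-methoxybenzoate F2. Baker–Venkataraman rearrangement (KOH, pyridine, 50 °C) gives 1-(2-hydroxy-3,4,5,6-tetramethoxyphenyl)-3-(4-methoxyphenyl)propane-1,3-dione F3, and acid cyclodehydration (cat. H2SO4, AcOH, 100 °C) closes the pyranone ring to give 19 directly.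

2. Step 6. O-acylation or double acylation of the enaminone enolate, consumption of 11 by N-acylation of the excess silylamide, or incomplete displacement of dimethylamine in the ring closure would all cut the supply of 13. Fallback (sulfur is introduced after the ring is built): it sets out from acid chloride 11 and comes back at sulfide 13. The lithium enolate of commercial (E)-4-methoxybut-3-en-2-one F4 (LiN(SiMe3)2, THF, −78 °C) is acylated with 11 to give (E)-5-methoxy-1-(4-methoxyphenyl)pent-4-ene-1,3-dione F5, which CF3CO2H cyclises to 2-(4-methoxyphenyl)-4H-pyran-4-one F6. Nucleophile-mediated α-iodination (I2, pyridine, CH2Cl2, rt), in which the amine adds to the unsubstituted C6 and so directs iodine to C5 rather than to C3, should give 5-iodo-2-(4-methoxyphenyl)-4H-pyran-4-one F7. C–S cross-coupling with thiol 6 (Pd2(dba)3 as zerovalent palladium source, Xantphos, iPr2NEt, dioxane, 100 °C) then gives 13.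

3. Step 2. Ketalisation of a ketone flanked by two α-alkoxy carbons may be slow, and the ketal may not lose methanol cleanly or may decompose on acidic distillation. Fallback (the enol oxygen is silylated instead of methylated, giving a 1,3-bis(silyloxy) diene): it sets out from β-keto ester 2 and comes back at tangeretin 19. Silylation of 2 (Me3SiCl, Et3N, toluene, rt) gives methyl 2,4-dimethoxy-3-(trimethylsilyloxy)but-2-enoate F8, and LiN(iPr)2/Me3SiCl (THF, −78 °C) gives 1,2,4-trimethoxy-1,3-bis(trimethylsilyloxy)buta-1,3-diene F9. Reaction of F9 with sulfoxide 14 under the step 8 conditions should give, after the same eliminations and desilylation, 5,7-dihydroxy-6,8-dimethoxy-2-(4-methoxyphenyl)chromen-4-one F10. Its two hydroxyl groups are methylated together under the step 9 conditions to give 19.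

**Further compounds**

F1 | step 8 | 1-(2-hydroxy-3,4,5,6-tetramethoxyphenyl)ethanone (purchased) | CC(=O)c1c(O)c(OC)c(OC)c(OC)c1OC
F2 | step 8 | 2-acetyl-3,4,5,6-tetramethoxyphenyl 4-methoxybenzoate | CC(=O)c1c(OC(=O)c2ccc(OC)cc2)c(OC)c(OC)c(OC)c1OC
F3 | step 8 | 1-(2-hydroxy-3,4,5,6-tetramethoxyphenyl)-3-(4-methoxyphenyl)propane-1,3-dione | COc1ccc(cc1)C(=O)CC(=O)c2c(O)c(OC)c(OC)c(OC)c2OC
F4 | step 6 | (E)-4-methoxybut-3-en-2-one (purchased) | CO/C=C/C(C)=O
F5 | step 6 | (E)-5-methoxy-1-(4-methoxyphenyl)pent-4-ene-1,3-dione | CO/C=C/C(=O)CC(=O)c1ccc(OC)cc1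
F6 | step 6 | 2-(4-methoxyphenyl)-4H-pyran-4-one | COc1ccc(-c2cc(=O)cco2)cc1
F7 | step 6 | 5-iodo-2-(4-methoxyphenyl)-4H-pyran-4-one | COc1ccc(-c2cc(=O)c(I)co2)cc1
F8 | step 2 | methyl 2,4-dimethoxy-3-(trimethylsilyloxy)but-2-enoate (E/Z mixture) | COCC(O[Si](C)(C)C)=C(OC)C(=O)OC
F9 | step 2 | 1,2,4-trimethoxy-1,3-bis(trimethylsilyloxy)buta-1,3-diene (mixture of geometric isomers) | COC=C(O[Si](C)(C)C)C(OC)=C(OC)O[Si](C)(C)C
F10 | step 2 | 5,7-dihydroxy-6,8-dimethoxy-2-(4-methoxyphenyl)chromen-4-one | COc1ccc(-c2cc(=O)c3c(O)c(OC)c(O)c(OC)c3o2)cc1
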